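**Plan**

1. Labels: ring A is the indane resorcinol ring; rings B and C are the two resorcinol rings of the eight-membered ring (C also carries the furan oxygen); rings D, E and F are the 4-oxyphenyl groups on indane C-3, on the methine C-α and on furan C-2′. Indane C-1 carries C-α and C-2 carries ring C; furan C-3′ lies between rings B and C.
2. Enabling feature: the cyclooctane (C-α, C-1, C-2, two carbons of ring C, C-3′, two carbons of ring B) is tied by two aryl–CH bonds, ring C–C-2 and ring B–C-3′. Each is at the ring carbon meta to both oxygens, out of reach of Friedel–Crafts chemistry, so a boron atom on C-2 is used to hold ring C, let ring B add to a nitrile carbon (future C-3′) on ring C, and then pass C-2 to ring C by a 1,2-shift.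
3. Retrosynthesis: open the furan (C-3′–C-2′ and O–C-2′) back to a C-3′ ketone; cut both aryl–CH bonds of the eight-membered ring at once (ring C nitrile plus an indanyl boronate carrying bromo ring B); then cut ring B–C-α (Friedel–Crafts), C-1–C-α (Nozaki–Hiyama–Kishi) and the indanone (hydroacylation).
4. Forward order: ring A with the five-membered ring, then C-α with ring E, boron on C-2, ring B on C-α, the eight-membered ring with ring C (key step), the dihydrofuran with ring F, and last the demethylation. Ring B is placed on C-α before ring C is present, so the C-α cation cannot collapse onto ring C.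
5. Stereochemistry: C-3 from a chiral rhodium catalyst; C-2 and C-1 from hydroboration anti to ring D (syn addition); C-α from facial control at the benzylic cation; C-2 is kept through the stereoretentive boron-to-carbon shift; C-3′ from protonation on the open face and C-2′ from thermodynamic trans ring closure.

Key step: step 8

Remark: the α-arylvinyl boronate and 2-bromo-4,6-dimethoxybenzaldehyde are taken as catalogue compounds, and the antipode of the rhodium ligand is chosen so that the (S)-indanone results.

**Route**

Step 1
Reactants: 1 2-bromo-3,5-dimethoxybenzaldehyde; 2 2-[1-(4-methoxyphenyl)ethenyl]-4,4,5,5-tetramethyl-1,3,2-dioxaborolane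
Product: 3 3,5-dimethoxy-2-[1-(4-methoxyphenyl)ethenyl]benzaldehyde
Conditions: Pd(OAc)2 (3 mol %), SPhos (6 mol %), K3PO4, toluene–H2O, 90 °C
Reagents that add atoms: none
Why: Suzuki–Miyaura coupling of the hindered, electron-rich aryl bromide with the α-arylvinyl boronate should proceed with a bulky biaryl phosphine, and the aldehyde is inert under these conditions.

Step 2
Reactants: 3 3,5-dimethoxy-2-[1-(4-methoxyphenyl)ethenyl]benzaldehyde
Product: 4 (3S)-4,6-dimethoxy-3-(4-methoxyphenyl)-2,3-dihydro-1H-inden-1-one
Conditions: [Rh((S)-BINAP)]ClO4 (5 mol %), CH2Cl2, 25 °C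
Reagents that add atoms: none
Why: Rhodium-catalysed asymmetric intramolecular alkene hydroacylation (the acyl rhodium hydride adds across the 1,1-disubstituted alkene and reductive elimination closes the five-membered ring) should give the 3-arylindanone, the (S) centre at C-3 being set by the chiral bisphosphine in the hydrometalation.

Step 3
Reactants: 4 (3S)-4,6-dimethoxy-3-(4-methoxyphenyl)-2,3-dihydro-1H-inden-1-one
Product: 5 (1S)-5,7-dimethoxy-1-(4-methoxyphenyl)-1H-inden-3-yl trifluoromethanesulfonate
Conditions: Tf2O, 2,6-di-tert-butyl-4-methylpyridine, CH2Cl2, 0 °C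
Reagents that add atoms: trifluoromethanesulfonic anhydride, O=S(=O)(OS(=O)(=O)C(F)(F)F)C(F)(F)F
Why: Enol triflate formation under non-basic conditions takes the only enolisable position (C-2) and avoids deprotonation of the doubly activated C-3–H of the indene product, so the stereocentre should survive.

Step 4
Reactants: 5 (1S)-5,7-dimethoxy-1-(4-methoxyphenyl)-1H-inden-3-yl trifluoromethanesulfonate; 6 4-methoxybenzaldehyde
Product: 7 [(1S)-5,7-dimethoxy-1-(4-methoxyphenyl)-1H-inden-3-yl](4-methoxyphenyl)methanol (both carbinol epimers)
Conditions: CrCl2 (4 equiv), NiCl2 (2 mol %), DMF, 25 °C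
Reagents that add atoms: none
Why: Nozaki–Hiyama–Kishi coupling of the alkenyl triflate with the aldehyde under neutral conditions should form the C-1–C-α bond without touching the base-sensitive C-3–H; the carbinol configuration is of no consequence because C-α is ionised in step 6.

Step 5
Reactants: 7 [(1S)-5,7-dimethoxy-1-(4-methoxyphenyl)-1H-inden-3-yl](4-methoxyphenyl)methanol
Product: 8 (4-methoxyphenyl)[(1S,2R,3S)-4,6-dimethoxy-3-(4-methoxyphenyl)-2-(4,4,5,5-tetramethyl-1,3,2-dioxaborolan-2-yl)-2,3-dihydro-1H-inden-1-yl]methanol (both carbinol epimers; ring D and the C-1 side chain cis to each other and trans to boron)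
Conditions: BH3·SMe2 (3 equiv), THF, 0 → 25 °C; pinacol, 25 °C
Reagents that add atoms: borane–dimethyl sulfide, [BH3-][S+](C)C; pinacol, CC(C)(O)C(C)(C)O
Why: Hydroboration of the trisubstituted styrene-type alkene should place boron on C-2 (anti-Markovnikov) from the face opposite ring D and deliver hydrogen to C-1 on the same face (syn addition), which gives the 1,2-trans-2,3-trans indane, and condensation with pinacol gives the stable boronic ester.

Step 6
Reactants: 8 the indanyl boronate carbinol; 9 1-bromo-3,5-dimethoxybenzene
Product: 10 2-[(1R,2S,3S)-1-[(R)-(2-bromo-4,6-dimethoxyphenyl)(4-methoxyphenyl)methyl]-4,6-dimethoxy-3-(4-methoxyphenyl)-2,3-dihydro-1H-inden-2-yl]-4,4,5,5-tetramethyl-1,3,2-dioxaborolane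
Conditions: 9 (5 equiv), TfOH (5 mol %), (CF3)2CHOH–CH2Cl2, −20 °C
Reagents that add atoms: none
Why: Friedel–Crafts alkylation in which the p-anisyl-stabilised cation at C-α is trapped by the bromoarene at its 2-position (para to one methoxy group, ortho to the other), which puts bromine on the ring B carbon meta to both oxygens, and the arene should approach the allylic-strain-minimised (H-eclipsed) cation on the face away from the ring A carbon on C-1 to give the (R) centre.

Step 7
Reactants: 11 2-bromo-4,6-dimethoxybenzaldehyde
Product: 12 2-bromo-4,6-dimethoxybenzonitrile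
Conditions: I2, aq. NH3, THF, 25 °C
Reagents that add atoms: ammonia, N
Why: Oxidative conversion of the aldehyde into the nitrile (aldimine, N-iodination, loss of HI) gives a small, linear electrophile for the future C-3′ that tolerates ortho-lithiation at low temperature.

Step 8
Reactants: 10 the bromoaryl indanyl boronate; 12 2-bromo-4,6-dimethoxybenzonitrile
Product: 17 eight-membered diaryl ketone (octamethyl ether; C-3′ as C=O; C-1 C-2 C-3 C-α as in the target), via aryllithium 13 (not isolated), via boronate complex 14 (not isolated), via cyclic iminoborate 15 (not isolated), via ketimine 16 (not isolated)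
Conditions: 12 (1.1 equiv), t-BuLi (2.0 equiv), THF–Et2O, −100 °C; add 10, −100 → −78 °C; t-BuLi (2.0 equiv), −100 → −40 °C; MeOH then NBS (1.05 equiv), −78 → 0 °C; 2 M HCl, THF, 40 °C
Reagents that add atoms: water, O
Why: Proposed new method: bromine–lithium exchange on 12 gives 13, which adds to the boronic ester of 10 to form boronate complex 14, so that boron on C-2 holds ring C next to ring B; boron is thereby protected, and a second bromine–lithium exchange on ring B is followed by Parham-type addition of the aryllithium to the nitrile carbon (ring B–C-3′ bond), closing the nine-membered boracycle 15 by 9-exo-dig attack. N-Bromosuccinimide then brominates ring C para to boron (between the two methoxy groups), the cationic character at the boron-bearing carbon triggers a suprafacial 1,2-shift of C-2 from boron to carbon, and methoxide-assisted loss of bromide and of the boryl group re-aromatises ring C, which contracts the boracycle to the eight-membered carbocycle (ring C–C-2 bond). The closest known reactions are the enantiospecific coupling of secondary boronic esters with electron-rich aryllithiums through electrophile-induced 1,2-metallate rearrangement and the Parham cyclisation of aryl bromides onto nitriles; new is their merger on one boron template, argued from the facts that a four-coordinate boronate is inert to t-BuLi and that the nitrile is shielded by two ortho substituents. No new stereocentre is formed: C-2 migrates with retention, so its configuration and the trans ring fusion are those fixed in step 5. The step needs exchange at the aryl bromide to outrun addition of t-BuLi to the nitrile, and bromination to occur on ring C and not on rings A, B, D or E; the first is secured by the low temperature and the flanking methoxy and borate groups, the second by the anionic boronate, which makes ring C by far the most nucleophilic arene. Both aryl carbons that are joined are meta to the ring oxygens, which is why an ipso-directed boron shift and an aryllithium addition are used in place of electrophilic substitution.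

Step 9
Reactants: 17 the eight-membered diaryl ketone
Product: 18 the same ketone with a free phenol on ring C ortho to the carbonyl group
Conditions: BCl3, CH2Cl2, −78 → 0 °C
Reagents that add atoms: none
Why: Chelation-controlled demethylation in which BCl3 binds the diaryl ketone and cleaves only the methoxy group ortho to it (on ring C, the sole such group in the molecule), freeing the oxygen that will close the furan.

Step 10
Reactants: 18 the phenol ketone; 19 (4-methoxybenzyl)magnesium chloride
Product: 20 tertiary carbinol at C-3′ carrying the 4-methoxybenzyl group (either carbinol configuration)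
Conditions: 19 (3 equiv), LaCl3·2LiCl, THF, −20 → 25 °C; aq. NH4Cl
Reagents that add atoms: none
Why: Grignard 1,2-addition in which the benzylic organomagnesium first deprotonates the phenol and then adds to the hindered diaryl ketone (LaCl3·2LiCl suppresses reduction), which installs C-2′ with ring F; the carbinol configuration is of no consequence because C-3′ is ionised in step 11.

Step 11
Reactants: 20 the tertiary carbinol
Product: 21 stenophyllol B octamethyl ether
Conditions: TsOH·H2O (20 mol %), toluene, 60 °C
Reagents that add atoms: none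
Why: Acid-mediated dehydrative cyclisation in which ionisation of the diaryl carbinol gives the triarylethene, protonation at C-3′ on the face opposite the three-carbon bridge (C-α, C-1, C-2) of the eight-membered ring gives the p-anisyl cation at C-2′, and reversible capture by the ring C phenol should close the 2,3-trans dihydrobenzofuran.

Step 12
Reactants: 21 stenophyllol B octamethyl ether
Product: 22 stenophyllol B
Conditions: BBr3 (16 equiv), CH2Cl2, −78 → 25 °C; then MeOH–H2O
Reagents that add atoms: none
Why: Lewis-acid ether cleavage of the eight aryl methyl ethers at low temperature should free all phenols, while the benzylic methines carry no leaving group and the only labile bond (O–C-2′) can re-close only to the trans ring.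

**Compound list**

1 | 2-bromo-3,5-dimethoxybenzaldehyde | O=Cc1cc(OC)cc(OC)c1Br | starting material
2 | 2-[1-(4-methoxyphenyl)ethenyl]-4,4,5,5-tetramethyl-1,3,2-dioxaborolane | COc1ccc(C(=C)B2OC(C)(C)C(C)(C)O2)cc1 | starting material
3 | 3,5-dimethoxy-2-[1-(4-methoxyphenyl)ethenyl]benzaldehyde | COc1ccc(C(=C)c2c(OC)cc(OC)cc2C=O)cc1 | intermediate
4 | (3S)-4,6-dimethoxy-3-(4-methoxyphenyl)-2,3-dihydro-1H-inden-1-one | COc1ccc([C@@H]2CC(=O)c3cc(OC)cc(OC)c32)cc1 | intermediate
5 | (1S)-5,7-dimethoxy-1-(4-methoxyphenyl)-1H-inden-3-yl trifluoromethanesulfonate | COc1ccc([C@@H]2C=C(OS(=O)(=O)C(F)(F)F)c3cc(OC)cc(OC)c32)cc1 | intermediate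
6 | 4-methoxybenzaldehyde | COc1ccc(C=O)cc1 | starting material
7 | [(1S)-5,7-dimethoxy-1-(4-methoxyphenyl)-1H-inden-3-yl](4-methoxyphenyl)methanol, both carbinol epimers | COc1ccc([C@@H]2C=C(C(O)c3ccc(OC)cc3)c3cc(OC)cc(OC)c32)cc1 | intermediate
8 | (4-methoxyphenyl)[(1S,2R,3S)-4,6-dimethoxy-3-(4-methoxyphenyl)-2-(4,4,5,5-tetramethyl-1,3,2-dioxaborolan-2-yl)-2,3-dihydro-1H-inden-1-yl]methanol, both carbinol epimers | COc1ccc([C@H]2c3c(OC)cc(OC)cc3[C@@H](C(O)c4ccc(OC)cc4)[C@@H]2B2OC(C)(C)C(C)(C)O2)cc1 | intermediate
9 | 1-bromo-3,5-dimethoxybenzene | COc1cc(Br)cc(OC)c1 | starting material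
10 | 2-[(1R,2S,3S)-1-[(R)-(2-bromo-4,6-dimethoxyphenyl)(4-methoxyphenyl)methyl]-4,6-dimethoxy-3-(4-methoxyphenyl)-2,3-dihydro-1H-inden-2-yl]-4,4,5,5-tetramethyl-1,3,2-dioxaborolane | COc1ccc([C@H]2c3c(OC)cc(OC)cc3[C@@H]([C@H](c4ccc(OC)cc4)c4c(OC)cc(OC)cc4Br)[C@@H]2B2OC(C)(C)C(C)(C)O2)cc1 | intermediate
11 | 2-bromo-4,6-dimethoxybenzaldehyde | O=Cc1c(Br)cc(OC)cc1OC | starting material
12 | 2-bromo-4,6-dimethoxybenzonitrile | N#Cc1c(Br)cc(OC)cc1OC | intermediate
13 | (2-cyano-3,5-dimethoxyphenyl)lithium | [Li]c1cc(OC)cc(OC)c1C#N | intermediate (not isolated)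
14 | lithium (2-cyano-3,5-dimethoxyphenyl)(pinacolato)borate of 10, boron on indane C-2, configuration as in 10 | [Li+].COc1ccc([C@H]2c3c(OC)cc(OC)cc3[C@@H]([C@H](c4ccc(OC)cc4)c4c(OC)cc(OC)cc4Br)[C@@H]2[B-]2(c3cc(OC)cc(OC)c3C#N)OC(C)(C)C(C)(C)O2)cc1 | intermediate (not isolated)
15 | dilithium salt of the nine-membered cyclic boronate in which ring B is bonded to the former nitrile carbon (N-lithio ketimine) and boron bridges C-2 and ring C | [Li+].[Li+].COc1ccc([C@H]2c3c(OC)cc(OC)cc3[C@H]3[C@H](c4ccc(OC)cc4)c4c(OC)cc(OC)cc4C(=[N-])c4c(OC)cc(OC)cc4[B-]4(OC(C)(C)C(C)(C)O4)[C@H]23)cc1 | intermediate (not isolated)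
16 | N–H ketimine of 17 (eight-membered ring closed, C-3′ as C=NH) | COc1ccc([C@H]2c3c(OC)cc(OC)cc3[C@H]3[C@H](c4ccc(OC)cc4)c4c(OC)cc(OC)cc4C(=N)c4c(OC)cc(OC)cc4[C@H]23)cc1 | intermediate (not isolated)
17 | eight-membered diaryl ketone, octamethyl ether, C-3′ as C=O between rings B and C, rings A, D and E and the four stereocentres C-1, C-2, C-3, C-α as in the target | COc1ccc([C@H]2c3c(OC)cc(OC)cc3[C@H]3[C@H](c4ccc(OC)cc4)c4c(OC)cc(OC)cc4C(=O)c4c(OC)cc(OC)cc4[C@H]23)cc1 | intermediate
18 | ketone 17 with the ring C methoxy group ortho to the carbonyl cleaved to the phenol | COc1ccc([C@H]2c3c(OC)cc(OC)cc3[C@H]3[C@H](c4ccc(OC)cc4)c4c(OC)cc(OC)cc4C(=O)c4c(O)cc(OC)cc4[C@H]23)cc1 | intermediate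
19 | (4-methoxybenzyl)magnesium chloride | COc1ccc(C[Mg]Cl)cc1 | starting material
20 | tertiary carbinol from 18: C-3′ bears OH and the 4-methoxybenzyl group (C-2′ as CH2, ring F), either carbinol configuration | COc1ccc([C@H]2c3c(OC)cc(OC)cc3[C@H]3[C@H](c4ccc(OC)cc4)c4c(OC)cc(OC)cc4C(O)(Cc4ccc(OC)cc4)c4c(O)cc(OC)cc4[C@H]23)cc1 | intermediate
21 | stenophyllol B octamethyl ether | COc1ccc([C@H]2c3c(OC)cc(OC)cc3[C@H]3[C@H](c4ccc(OC)cc4)c4c(OC)cc(OC)cc4[C@@H]4c5c(cc(OC)cc5[C@H]23)O[C@H]4c2ccc(OC)cc2)cc1 | intermediate
22 | stenophyllol B | Oc1ccc([C@H]2c3c(O)cc(O)cc3[C@H]3[C@H](c4ccc(O)cc4)c4c(O)cc(O)cc4[C@@H]4c5c(cc(O)cc5[C@H]23)O[C@H]4c2ccc(O)cc2)cc1 | target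

**Summary and risks**

Total step count: 12. Longest linear sequence: 11 steps (steps 1–6 and 8–12).

Steps most likely to fail:

Step 8 (Proposed new method). What may go wrong: t-BuLi may add to the boronate-bound nitrile faster than it exchanges the ring B bromide; the nine-membered boracycle may not close; or the hindered boronate complex may form too slowly, so that the lithiated nitrile self-condenses. Fallback with known chemistry, from 10 and 12 back to 17: the boronate coupling is run alone (13 plus 10, then N-bromosuccinimide) and the bromo nitrile F1 is isolated. A separate Parham cyclisation of F1 (t-BuLi, THF, −100 °C, high dilution) then closes the eight-membered ring directly to ketimine 16, and acid hydrolysis gives 17.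

Step 6. What may go wrong: poor or reversed facial selectivity at C-α, attack at the 4-position of the bromoarene, or loss of the C-1 proton from the cation with scrambling of C-1. Fallback, from 5 back to 10, with the roles of the two aryl groups exchanged: Nozaki–Hiyama–Kishi coupling of 5 with aldehyde 11 gives the allylic alcohol F2; hydroboration and pinacol condensation as in step 5 give the boronate carbinol F3; Friedel–Crafts reaction of F3 with anisole (para attack) gives 10. The cation then carries ring B and ring E is the incoming arene, so the same facial bias delivers the other configuration at C-α, and the regiochemical question on the bromoarene no longer arises.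

Step 11. What may go wrong: protonation of the triarylethene on the wrong face of C-3′, which would give the C-3′/C-2′ epimeric trans-dihydrofuran. Fallback, from 18 back to 21, in which carbon and not hydrogen is delivered to C-3′: NaBH4 reduction of 18 gives the o-hydroxybenzhydrol F4. Its o-quinone methide F5, generated in the flask (Cs2CO3, CH2Cl2, 40 °C), undergoes [4+1] annulation with the sulfur ylide from (4-methoxybenzyl)dimethylsulfonium triflate to give the trans-dihydrobenzofuran 21. The nucleophile, not a proton, now adds to the open face of C-3′, which inverts the outcome at that centre.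

**Further compounds**

F1 | step 8 | 2-[(1R,2S,3S)-1-[(R)-(2-bromo-4,6-dimethoxyphenyl)(4-methoxyphenyl)methyl]-4,6-dimethoxy-3-(4-methoxyphenyl)-2,3-dihydro-1H-inden-2-yl]-4,6-dimethoxybenzonitrile (ring C on C-2 with retention, ring fusion not yet closed) | COc1ccc([C@H]2c3c(OC)cc(OC)cc3[C@@H]([C@H](c4ccc(OC)cc4)c4c(OC)cc(OC)cc4Br)[C@@H]2c2cc(OC)cc(OC)c2C#N)cc1
F2 | step 6 | (2-bromo-4,6-dimethoxyphenyl)[(1S)-5,7-dimethoxy-1-(4-methoxyphenyl)-1H-inden-3-yl]methanol, both carbinol epimers | COc1ccc([C@@H]2C=C(C(O)c3c(OC)cc(OC)cc3Br)c3cc(OC)cc(OC)c32)cc1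
F3 | step 6 | (2-bromo-4,6-dimethoxyphenyl)[4,6-dimethoxy-3-(4-methoxyphenyl)-2-(4,4,5,5-tetramethyl-1,3,2-dioxaborolan-2-yl)-2,3-dihydro-1H-inden-1-yl]methanol, ring configuration as in 8, both carbinol epimers | COc1ccc([C@H]2c3c(OC)cc(OC)cc3[C@@H](C(O)c4c(OC)cc(OC)cc4Br)[C@@H]2B2OC(C)(C)C(C)(C)O2)cc1
F4 | step 11 | o-hydroxybenzhydrol from 18 (C-3′ as CH–OH, either configuration) | COc1ccc([C@H]2c3c(OC)cc(OC)cc3[C@H]3[C@H](c4ccc(OC)cc4)c4c(OC)cc(OC)cc4C(O)c4c(O)cc(OC)cc4[C@H]23)cc1
F5 | step 11 | o-quinone methide from F4 (C-3′ exocyclic to dearomatised ring C), formed and consumed in the flask | COc1ccc([C@H]2c3c(OC)cc(OC)cc3[C@H]3[C@H](c4ccc(OC)cc4)c4c(OC)cc(OC)cc4C=C4C(=O)C=C(OC)C=C4[C@H]23)cc1
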